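**Retrosynthetic overview**

- Xanthogalenol ⇒ (acid removal of two MOM groups) protected chalcone ⇒ (Claisen–Schmidt disconnection at Cα=Cβ) ring A methyl ketone plus MOM-protected 4-hydroxybenzaldehyde; ring B is bought.
- Ring A methyl ketone ⇒ (benzylic oxidation, desilylation) a phenol in which the acetyl group is latent as a silylated 1-hydroxyethyl group.
- Ring A is the only ring made. It is a pentasubstituted benzene with mutually meta oxygens at C2', C4' and C6', carbon groups at C1' (acyl) and C3' (prenyl), and H only at C5'. A vinylketene/ynol ether benzannulation of a 3-methoxy-2-prenylcyclobutenone with a siloxyalkyne delivers exactly this pattern, forming C1'–C6', C2'–C3' and C5'–C6'.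
- Cyclobutenone ⇒ ketene plus a prenylated methoxyalkyne (from chloroacetaldehyde dimethyl acetal and prenyl bromide); siloxyalkyne ⇒ Kowalski homologation and O-silylation of TBS-protected ethyl (S)-lactate.

Key step: step 5

Remark: the lactate-derived carbinol centre is a spectator that is oxidized away in step 8; it is drawn (S) throughout and any erosion on the way is without consequence. Ketene for step 2 is generated from acetone in a ketene generator.

**Route**

Step 1
Reactants: 1 2-chloro-1,1-dimethoxyethane; 2 prenyl bromide (1-bromo-3-methylbut-2-ene)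
Product: 4 1-methoxy-5-methylhex-4-en-1-yne, via lithium methoxyacetylide 3 (not isolated)
Conditions: LiNEt2 (3 equiv, from Et2NH and n-BuLi), THF, 0 °C; then DMPU, 2, −78 °C → rt
Reagents that add atoms: none
Why: Three equivalents of lithium amide strip methanol and then HCl from the chloroacetal and deprotonate the resulting methoxyacetylene, and acetylide 3 displaces bromide from the primary allylic bromide (SN2 alkylation of an alkoxyacetylide, the usual one-pot entry to 1-alkoxyalk-1-ynes).

Step 2
Reactants: 4 1-methoxy-5-methylhex-4-en-1-yne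
Product: 5 3-methoxy-2-(3-methylbut-2-enyl)cyclobut-2-en-1-one
Conditions: ketene (gas, excess, from acetone pyrolysis), CH2Cl2, −20 → 0 °C
Reagents that add atoms: ketene, C=C=O
Why: Thermal [2+2] cycloaddition of ketene to the ynol ether, in which the nucleophilic alkyne carbon bearing the prenyl group bonds to the ketene carbonyl carbon so that the methoxy group ends up β to the carbonyl (known 3-alkoxycyclobutenone synthesis); the unactivated trisubstituted alkene is inert to ketene.

Step 3
Reactants: 6 ethyl (S)-lactate
Product: 7 ethyl (S)-2-(tert-butyldimethylsilyloxy)propanoate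
Conditions: TBSCl, imidazole, DMF, 0 °C → rt
Reagents that add atoms: tert-butyldimethylsilyl chloride, CC(C)(C)[Si](C)(C)Cl
Why: Standard imidazole-promoted silylation of a secondary alcohol, which leaves the stereocentre untouched.

Step 4
Reactants: 7 ethyl (S)-2-(tert-butyldimethylsilyloxy)propanoate
Product: 10 (S)-3-(tert-butyldimethylsilyloxy)-1-(triisopropylsilyloxy)but-1-yne, via dibromoketone enolate 8 (not isolated), via lithium ynolate 9 (not isolated)
Conditions: CH2Br2, lithium 2,2,6,6-tetramethylpiperidide, THF, −78 °C; 7; LiN(SiMe3)2; n-BuLi, −78 → 0 °C; iPr3SiCl, −78 °C → rt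
Reagents that add atoms: dibromomethane, BrCBr; chlorotriisopropylsilane, CC(C)[Si](Cl)(C(C)C)C(C)C
Why: Kowalski ester homologation, in which LiCHBr2 adds to the ester, enolate 8 undergoes bromine–lithium exchange and carbenoid 1,2-shift of the carbinol carbon (with retention) to ynolate 9, and the bulky silyl chloride traps 9 on oxygen to give the siloxyalkyne.

Step 5
Reactants: 5 3-methoxy-2-(3-methylbut-2-enyl)cyclobut-2-en-1-one; 10 (S)-3-(tert-butyldimethylsilyloxy)-1-(triisopropylsilyloxy)but-1-yne
Product: 15 2-[(S)-1-(tert-butyldimethylsilyloxy)ethyl]-5-methoxy-4-(3-methylbut-2-enyl)-3-(triisopropylsilyloxy)phenol, via vinylketene 11 (not isolated), via vinylcyclobutenone 12 (not isolated), via dienylketene 13 (not isolated), via cyclohexadienone 14 (not isolated)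
Conditions: 10 (1.3 equiv), PhMe, 110 °C, sealed tube, Ar
Reagents that add atoms: none
Why: Danheiser-type benzannulation, a thermal pericyclic cascade: 4π electrocyclic opening of 5 gives vinylketene 11, whose ketene C=C adds [2+2] to the electron-rich alkyne of 10 to give 12, which opens again (4π) to dienylketene 13 and closes to dienone 14 before tautomerizing to phenol 15. Ring A is closed by a thermal disrotatory 6π electrocyclization that makes C5'–C6', after the [2+2] step has already made C1'–C6' and C2'–C3'. No stereocentre is created in 15 (the quaternary carbon of 12 is lost on ring opening) and the lactate-derived centre is a bystander. The selectivity required is regiochemical and is secured by polarity: the alkyne carbon remote from the siloxy group is the nucleophilic one and bonds to the electrophilic ketene carbonyl carbon, which places the silyloxyethyl group between the new OH and the OTIPS group while the cyclobutenone fixes prenyl at C3', methoxyl at C4' and H at C5'. Opening of 12 is reversible, so both rotational modes drain through the trienone geometry that can cyclize. The closest known reaction type is the same annulation of 3-alkylcyclobutenones with triisopropylsiloxyalkynes; the vinylogous-ester cyclobutenone 5 is expected to open more slowly, hence 110 °C and an excess of 10.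

Step 6
Reactants: 15 2-[(S)-1-(tert-butyldimethylsilyloxy)ethyl]-5-methoxy-4-(3-methylbut-2-enyl)-3-(triisopropylsilyloxy)phenol
Product: 16 tert-butyl{(S)-1-[4-methoxy-6-(methoxymethoxy)-3-(3-methylbut-2-enyl)-2-(triisopropylsilyloxy)phenyl]ethoxy}dimethylsilane (the MOM ether of 15)
Conditions: MOMCl, iPr2NEt, CH2Cl2, 0 °C → rt
Reagents that add atoms: chloromethyl methyl ether, COCCl
Why: O-alkylation of the only free phenol by the reactive α-chloro ether under amine base (MOM protection); both silyl ethers are inert.

Step 7
Reactants: 16 the MOM ether of 15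
Product: 17 2-[(S)-1-hydroxyethyl]-5-methoxy-3-(methoxymethoxy)-6-(3-methylbut-2-enyl)phenol
Conditions: Bu4NF, AcOH (1:1), THF, 0 °C → rt
Reagents that add atoms: none
Why: Fluoride-mediated desilylation cleaves the aryl TIPS ether quickly and the hindered benzylic TBS ether more slowly, and the acetic acid buffer keeps the liberated phenol protonated so that quinone-methide formation at the ortho-hydroxybenzylic position should be suppressed.

Step 8
Reactants: 17 2-[(S)-1-hydroxyethyl]-5-methoxy-3-(methoxymethoxy)-6-(3-methylbut-2-enyl)phenol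
Product: 18 1-[2-hydroxy-4-methoxy-6-(methoxymethoxy)-3-(3-methylbut-2-enyl)phenyl]ethanone
Conditions: activated MnO2 (excess), CH2Cl2, rt
Reagents that add atoms: none
Why: MnO2 oxidation of an electron-rich benzylic alcohol to the aryl ketone, which is stabilized by hydrogen bonding to the 2'-OH; the prenyl alkene and MOM ether are inert and the spectator stereocentre is erased here.

Step 9
Reactants: 19 4-hydroxybenzaldehyde
Product: 20 4-(methoxymethoxy)benzaldehyde
Conditions: MOMCl, iPr2NEt, CH2Cl2, 0 °C → rt
Reagents that add atoms: chloromethyl methyl ether, COCCl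
Why: MOM protection of the phenol, which prevents formation of the deactivating phenoxide in the base-mediated condensation.

Step 10
Reactants: 18 1-[2-hydroxy-4-methoxy-6-(methoxymethoxy)-3-(3-methylbut-2-enyl)phenyl]ethanone; 20 4-(methoxymethoxy)benzaldehyde
Product: 22 (E)-1-[2-hydroxy-4-methoxy-6-(methoxymethoxy)-3-(3-methylbut-2-enyl)phenyl]-3-[4-(methoxymethoxy)phenyl]prop-2-en-1-one, via aldol adduct 21 (not isolated)
Conditions: KOH (excess), EtOH/H2O, 0 °C → rt
Reagents that add atoms: none
Why: Claisen–Schmidt condensation, in which the methyl ketone enolate adds to the non-enolizable aldehyde and E1cB dehydration of 21 gives the thermodynamically preferred E-enone; the 2'-phenoxide and the MOM ethers tolerate KOH.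

Step 11
Reactants: 22 the bis-MOM chalcone
Product: 23 xanthogalenol, (E)-1-[2,6-dihydroxy-4-methoxy-3-(3-methylbut-2-enyl)phenyl]-3-(4-hydroxyphenyl)prop-2-en-1-one
Conditions: aq. HCl, MeOH, rt, short reaction time
Reagents that add atoms: none
Why: Acid-catalysed methanolysis of the two aryl MOM acetals under mild conditions, kept brief so that flavanone closure and cyclization onto the prenyl group should not compete; the E-alkene is unaffected.

**Compound list**

1 | 2-chloro-1,1-dimethoxyethane (chloroacetaldehyde dimethyl acetal) | COC(CCl)OC | starting material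
2 | prenyl bromide (1-bromo-3-methylbut-2-ene) | CC(C)=CCBr | starting material
3 | lithium methoxyacetylide | [Li]C#COC | intermediate
4 | 1-methoxy-5-methylhex-4-en-1-yne | COC#CCC=C(C)C | intermediate
5 | 3-methoxy-2-(3-methylbut-2-enyl)cyclobut-2-en-1-one | COC1=C(CC=C(C)C)C(=O)C1 | intermediate
6 | ethyl (S)-lactate | C[C@H](O)C(=O)OCC | starting material
7 | ethyl (S)-2-(tert-butyldimethylsilyloxy)propanoate | C[C@H](O[Si](C)(C)C(C)(C)C)C(=O)OCC | intermediate
8 | lithium (S)-1,1-dibromo-3-(tert-butyldimethylsilyloxy)but-1-en-2-olate | C[C@H](O[Si](C)(C)C(C)(C)C)C(O[Li])=C(Br)Br | intermediate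
9 | lithium (S)-3-(tert-butyldimethylsilyloxy)but-1-yn-1-olate | C[C@H](O[Si](C)(C)C(C)(C)C)C#CO[Li] | intermediate
10 | (S)-3-(tert-butyldimethylsilyloxy)-1-(triisopropylsilyloxy)but-1-yne | C[C@H](O[Si](C)(C)C(C)(C)C)C#CO[Si](C(C)C)(C(C)C)C(C)C | intermediate
11 | 3-methoxy-2-(3-methylbut-2-enyl)buta-1,3-dien-1-one (vinylketene) | C=C(OC)C(CC=C(C)C)=C=O | intermediate
12 | 2-[(S)-1-(tert-butyldimethylsilyloxy)ethyl]-4-(1-methoxyvinyl)-4-(3-methylbut-2-enyl)-3-(triisopropylsilyloxy)cyclobut-2-en-1-one (either configuration at C4) | O=C1C([C@H](C)O[Si](C)(C)C(C)(C)C)=C(O[Si](C(C)C)(C(C)C)C(C)C)C1(CC=C(C)C)C(OC)=C | intermediate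
13 | (3E)-2-[(S)-1-(tert-butyldimethylsilyloxy)ethyl]-5-methoxy-4-(3-methylbut-2-enyl)-3-(triisopropylsilyloxy)hexa-1,3,5-trien-1-one (ketene carbon and methoxyvinyl group cis) | O=C=C([C@H](C)O[Si](C)(C)C(C)(C)C)/C(O[Si](C(C)C)(C(C)C)C(C)C)=C(CC=C(C)C)\C(OC)=C | intermediate
14 | 2-[(S)-1-(tert-butyldimethylsilyloxy)ethyl]-5-methoxy-4-(3-methylbut-2-enyl)-3-(triisopropylsilyloxy)cyclohexa-2,4-dien-1-one | O=C1CC(OC)=C(CC=C(C)C)C(O[Si](C(C)C)(C(C)C)C(C)C)=C1[C@H](C)O[Si](C)(C)C(C)(C)C | intermediate
15 | 2-[(S)-1-(tert-butyldimethylsilyloxy)ethyl]-5-methoxy-4-(3-methylbut-2-enyl)-3-(triisopropylsilyloxy)phenol | COc1cc(O)c([C@H](C)O[Si](C)(C)C(C)(C)C)c(O[Si](C(C)C)(C(C)C)C(C)C)c1CC=C(C)C | intermediate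
16 | tert-butyl{(S)-1-[4-methoxy-6-(methoxymethoxy)-3-(3-methylbut-2-enyl)-2-(triisopropylsilyloxy)phenyl]ethoxy}dimethylsilane | COc1cc(OCOC)c([C@H](C)O[Si](C)(C)C(C)(C)C)c(O[Si](C(C)C)(C(C)C)C(C)C)c1CC=C(C)C | intermediate
17 | 2-[(S)-1-hydroxyethyl]-5-methoxy-3-(methoxymethoxy)-6-(3-methylbut-2-enyl)phenol | COc1cc(OCOC)c([C@H](C)O)c(O)c1CC=C(C)C | intermediate
18 | 1-[2-hydroxy-4-methoxy-6-(methoxymethoxy)-3-(3-methylbut-2-enyl)phenyl]ethanone | COc1cc(OCOC)c(C(C)=O)c(O)c1CC=C(C)C | intermediate
19 | 4-hydroxybenzaldehyde | O=Cc1ccc(O)cc1 | starting material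
20 | 4-(methoxymethoxy)benzaldehyde | COCOc1ccc(C=O)cc1 | intermediate
21 | 3-hydroxy-1-[2-hydroxy-4-methoxy-6-(methoxymethoxy)-3-(3-methylbut-2-enyl)phenyl]-3-[4-(methoxymethoxy)phenyl]propan-1-one (racemic at C3) | COc1cc(OCOC)c(C(=O)CC(O)c2ccc(OCOC)cc2)c(O)c1CC=C(C)C | intermediate
22 | (E)-1-[2-hydroxy-4-methoxy-6-(methoxymethoxy)-3-(3-methylbut-2-enyl)phenyl]-3-[4-(methoxymethoxy)phenyl]prop-2-en-1-one | COc1cc(OCOC)c(C(=O)/C=C/c2ccc(OCOC)cc2)c(O)c1CC=C(C)C | intermediate
23 | xanthogalenol | COc1cc(O)c(C(=O)/C=C/c2ccc(O)cc2)c(O)c1CC=C(C)C | target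

**Step count**

Total: 11 steps. Longest linear sequence: 8 steps (steps 1, 2, 5, 6, 7, 8, 10, 11; the lactate branch through steps 3 and 4 is equally long).

**Steps most likely to fail**

Step 5 (benzannulation). The vinylogous-ester cyclobutenone may open to the vinylketene too slowly at temperatures the siloxyalkyne tolerates. Rearrangement of the siloxyalkyne to a silylketene, or acylation of the product phenol by ketene intermediates, could then outrun the annulation. The fallback gives up the ring construction for classical phloroacetophenone chemistry and sets out from prenyl bromide 2. DBU-mediated C-prenylation (THF, rt) of purchased 2',6'-dihydroxy-4'-methoxyacetophenone F1 should give 2',6'-dihydroxy-4'-methoxy-3'-(3-methylbut-2-enyl)acetophenone F2, a single C-regioisomer by symmetry. Mono-protection with one equivalent of MOMCl and iPr2NEt at the less hindered hydroxyl (the one flanked by H; the hydroxyl between prenyl and acetyl stays chelated) comes back to the route at 18.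

Step 4 (Kowalski homologation and O-silylation). The carbenoid base may enolize the α-silyloxy ester instead of adding to it, the carbenoid rearrangement may stall, or silylation may go to carbon. The fallback builds the same ynolate by acetylide oxidation and sets out from 7. Reduction with iBu2AlH (CH2Cl2, −78 °C) should give (S)-2-(tert-butyldimethylsilyloxy)propanal F3, and Ohira–Bestmann homologation (dimethyl 1-diazo-2-oxopropylphosphonate, K2CO3, MeOH) should give (S)-3-(tert-butyldimethylsilyloxy)but-1-yne F4. Lithiation with n-BuLi and oxidation of the acetylide with LiOOtBu (from tBuOOH and LiN(SiMe3)2) should lead to ynolate 9, and trapping with iPr3SiOTf comes back to the route at 10.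

Step 7 (global desilylation). Once the aryl silyl ether has been cleaved, the ortho-phenol can expel the benzylic silyloxy or hydroxy group (quinone-methide formation followed by tautomerization to a vinylarene or oligomerization), or the hindered benzylic silyl ether may be cleaved incompletely. The fallback reverses the order of events so that the ketone is in place before the ortho-phenol is freed, and sets out from 16. HF·pyridine buffered with pyridine (THF, 0 °C) should cleave only the alkyl TBS ether to give (S)-1-[4-methoxy-6-(methoxymethoxy)-3-(3-methylbut-2-enyl)-2-(triisopropylsilyloxy)phenyl]ethanol F5. Dess–Martin periodinane (NaHCO3, CH2Cl2) should give 1-[4-methoxy-6-(methoxymethoxy)-3-(3-methylbut-2-enyl)-2-(triisopropylsilyloxy)phenyl]ethanone F6, and Bu4NF (THF, 0 °C) then removes the aryl TIPS group and comes back to the route at 18.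

**Further compounds**

F1 | step 5 | 2',6'-dihydroxy-4'-methoxyacetophenone (purchased) | CC(=O)c1c(O)cc(OC)cc1O
F2 | step 5 | 2',6'-dihydroxy-4'-methoxy-3'-(3-methylbut-2-enyl)acetophenone | CC(=O)c1c(O)cc(OC)c(CC=C(C)C)c1O
F3 | step 4 | (S)-2-(tert-butyldimethylsilyloxy)propanal | C[C@H](O[Si](C)(C)C(C)(C)C)C=O
F4 | step 4 | (S)-3-(tert-butyldimethylsilyloxy)but-1-yne | C[C@H](O[Si](C)(C)C(C)(C)C)C#C
F5 | step 7 | (S)-1-[4-methoxy-6-(methoxymethoxy)-3-(3-methylbut-2-enyl)-2-(triisopropylsilyloxy)phenyl]ethanol | COc1cc(OCOC)c([C@H](C)O)c(O[Si](C(C)C)(C(C)C)C(C)C)c1CC=C(C)C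
F6 | step 7 | 1-[4-methoxy-6-(methoxymethoxy)-3-(3-methylbut-2-enyl)-2-(triisopropylsilyloxy)phenyl]ethanone | COc1cc(OCOC)c(C(C)=O)c(O[Si](C(C)C)(C(C)C)C(C)C)c1CC=C(C)C
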